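The epsilon run at its last reading, 3.00 d, holds 51.8% left-handed product against 0.4% right-handed product, and alder looks nearly the same flask: its loading of free catalyst times its time is 1.11 times epsilon's, with the same racemization catalyst. Larch stands to the gamma run as 1.28 to one on that count. I therefore expect larch and alder to reach about as far as those two runs did.

common to all: left-handed substrate 0.050 M; right-handed substrate 0.050 M; gas 17 mM (held); racemization catalyst 1 mol%
- gamma: free catalyst 0.13 mol%; run made earlier
- epsilon: free catalyst 0.3 mol%; run made earlier
- larch: free catalyst 0.2 mol%; time 2.5 d
- alder: free catalyst 0.2 mol%; time 5.0 d

| run | time / d | left-handed product / % | right-handed product / % |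
|---|---|---|---|
| gamma | 0.250 | 3.9 | 0.4 |
| gamma | 0.833 | 11.0 | 0.1 |
| gamma | 1.25 | 16.9 | 0.2 |
| gamma | 2.00 | 24.7 | 0.4 |
| gamma | 3.00 | 33.5 | 0.3 |
| epsilon | 0.250 | 7.9 | 0.2 |
| epsilon | 0.417 | 12.5 | 0 |
| epsilon | 0.833 | 22.8 | 0.2 |
| epsilon | 1.67 | 37.1 | 0.6 |
| epsilon | 3.00 | 51.8 | 0.4 |

(standard deviation of a reading: 0.3 percentage points)

- free catalyst is single-handed; left-handed substrate and right-handed substrate are mirror images of each other, charged as a racemate, each of them at the stated concentration
- at the start none of the gas is in solution
- an excess is the difference of the two amounts in percent of their sum
- an excess is below zero if the other one leads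

* which one finishes higher in excess of left-handed product over right-handed product in the product ("neither" within 2 percentage points) (larch / alder / neither)
* excess of left-handed product over right-handed product in the product at the end, larch
* excess of left-handed product over right-handed product in the product at the end, alder

I carry one quantity, the leak, meaning the right-handed product made so far per left-handed product made so far. With both hands passing through the same catalyst, it is the mean of [right-handed substrate]/[left-handed substrate], taken over the left-handed product as it forms, divided by the selectivity factor of this dynamic kinetic resolution. The two last readings pooled give my reading, whose right-handed parts, 0.3% and 0.4%, are of like size to the scatter of 0.3 percentage points on each: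

leak = 0.00821, give or take 0.00497

excess = (1 − leak)/(1 + leak) = 98.4%

The excess falls by about twice any rise in the leak, so the margin of 2 points corresponds to a gap in leak of 0.0100. With my pooled reading taken as larch's leak, alder's leak has to be 2.22 times that to be told apart from it, and the last readings of gamma and epsilon, which give 0.00896 and 0.00772 with their scatter, stand closer together than that, so I say neither.

The forecast also says neither, with 98% for larch and 97.8% for alder, “so neither clearly wins”; my figure for both, a reading with its scatter, is higher than its figures.

The flask gives neither, with 98.1% for larch and 97.6% for alder.

    partner + free catalyst + left-handed substrate → free catalyst + left-handed product (k = 3.40 /M²/s)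
    partner + free catalyst + right-handed substrate → free catalyst + right-handed product (k = 0.0230 /M²/s)
    left-handed substrate + racemization catalyst ⇌ right-handed substrate + racemization catalyst, rate k3*[racemization catalyst]*[left-handed substrate] forward; the back reaction follows from the equilibrium constant (k = 0.0110 /M/s)
    gas ⇌ partner, rate k4*(csat - [partner]) (kL = 6.20 × 10⁻⁴ /s)
    racemization catalyst ⇌ dormant form (K = 2.20, k = 7.40 × 10⁻⁶ /s)

The leak is 0.00982 in larch and 0.0121 in alder, a difference of 0.00228, smaller than the gap. In larch, the step through free catalyst uses left-handed substrate 1.4 times as fast as forward racemization at 0.532 d and 2.7 times as fast at 2.50 d, when left-handed substrate stands at 20.0% and right-handed substrate at 41.1%. The larch flask read at 10 d has a leak of 0.0147, still 0.00488 above larch at its asked time, under the gap, and its excess is 97.1%.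

The numbers in the tables are calculated with made-up constants; scatter was added.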